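**Plan**
1. Retrosynthesis: the carbocycle is opened last at C7–C8 and C8–C8a, with C8 traced back to carbon monoxide. This leaves a 4‑ylidene‑4H‑pyran with a triflate on C8a and the arm C5(Cl)–C6(=O)–C7H(Me)OAc. The C4a=C5 bond is then cut back to a γ‑pyranone carbonyl plus but‑3‑yn‑2‑ol, and the C9=C10 alkene to a phosphonate plus an enal.
2. Forward: the pyran ring is bought as chlorokojic acid; its 5‑OH becomes the C8a–OTf handle and its CH2Cl anchors the side chain. An HWE reaction joins the dienyl chain, acetylide addition with Meyer–Schuster rearrangement builds C5–C7, and acetylation and C5 chlorination follow. A Pd‑catalysed carbonylative cyclisation closes the carbocycle as the last ring.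
3. Enabling feature: in the 4‑ylidene‑pyran, the C8a–O bond and C7 (the only enolisable carbon) lie 1,5 to each other across C4a=C5–C6. One CO therefore bridges them into the six‑membered ene‑1,3‑dione ring, and the push–pull C4a=C5 bond rotates, so both geometric isomers can react.
4. Stereochemistry: C13 (S) comes from (S)‑2‑methylbutan‑1‑ol, and both E alkenes from the Wittig and HWE steps. C7 (R) is set in the key step by the chiral ligand on palladium, from a precursor that is racemic at C7 (enantioconvergent through the planar enolate).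

Key step: step 9

Remark: atom numbers are those of the isochromene core of the target (O2, C1, C3, C4, C4a, C5–C8, C8a; side chain C9–C15) and are used for all intermediates.

Step 1
Reactants: 1 (S)-2-methylbutan-1-ol
Product: 2 (S)-2-methylbutanal
Conditions: TEMPO (cat.), KBr (cat.), NaOCl, NaHCO3, CH2Cl2/H2O, 0 °C; dried solution used directly
Reagents that add atoms: none
Why: TEMPO/hypochlorite (Anelli) oxidation should stop at the aldehyde under buffered two‑phase conditions that do not enolise the α‑stereocentre, and the aldehyde is used at once.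

Step 2
Reactants: 2 (S)-2-methylbutanal; 3 2-(triphenylphosphoranylidene)propanal
Product: 4 (2E,4S)-2,4-dimethylhex-2-enal
Conditions: toluene, 80 °C
Reagents that add atoms: none
Why: Wittig olefination with the formyl‑stabilised ylide should give the E trisubstituted enal, and the neutral conditions leave the allylic stereocentre untouched.

Step 3
Reactants: 5 chlorokojic acid [2-(chloromethyl)-5-hydroxy-4H-pyran-4-one]
Product: 6 6-(chloromethyl)-4-oxo-4H-pyran-3-yl trifluoromethanesulfonate
Conditions: Tf2O, 2,6-lutidine, CH2Cl2, −78 → 0 °C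
Reagents that add atoms: trifluoromethanesulfonic anhydride, O=S(=O)(OS(=O)(=O)C(F)(F)F)C(F)(F)F
Why: O‑sulfonylation of the acidic enol hydroxyl of the 3‑hydroxy‑4‑pyranone, with a hindered base that should not displace the activated chloride.

Step 4
Reactants: 6 6-(chloromethyl)-4-oxo-4H-pyran-3-yl trifluoromethanesulfonate
Product: 7 diethyl {[4-oxo-5-(trifluoromethanesulfonyloxy)-4H-pyran-2-yl]methyl}phosphonate
Conditions: P(OEt)3 (neat), 110 °C
Reagents that add atoms: triethyl phosphite, CCOP(OCC)OCC
Why: Michaelis–Arbuzov reaction at the primary, pyranone‑activated chloride; the vinyl triflate is expected to be inert to the phosphite.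

Step 5
Reactants: 7 diethyl {[4-oxo-5-(trifluoromethanesulfonyloxy)-4H-pyran-2-yl]methyl}phosphonate; 4 (2E,4S)-2,4-dimethylhex-2-enal
Product: 8 6-[(1E,3E,5S)-3,5-dimethylhepta-1,3-dien-1-yl]-4-oxo-4H-pyran-3-yl trifluoromethanesulfonate
Conditions: LiHMDS, THF, −78 °C; then 4, −78 → 0 °C
Reagents that add atoms: none
Why: Horner–Wadsworth–Emmons olefination of the pyranone‑stabilised phosphonate carbanion with the enal should give the new C9=C10 alkene E, as is usual for conjugation‑stabilised phosphonates.

Step 6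
Reactants: 8 6-[(1E,3E,5S)-3,5-dimethylhepta-1,3-dien-1-yl]-4-oxo-4H-pyran-3-yl trifluoromethanesulfonate; 9 but-3-yn-2-ol (racemic)
Product: 11 6-[(1E,3E,5S)-3,5-dimethylhepta-1,3-dien-1-yl]-4-(3-hydroxy-2-oxobutylidene)-4H-pyran-3-yl trifluoromethanesulfonate (E/Z at C4a=C5, both C7 epimers), via propargylic diol 10 (not isolated)
Conditions: 9, n-BuLi (2 equiv per 9), THF, −78 °C; then 8, −78 °C; then 2 M aq HCl, THF, 0 °C → rt
Reagents that add atoms: none
Why: 1,2‑addition of the lithium acetylide to the γ‑pyranone carbonyl, then acid‑induced Meyer–Schuster rearrangement (ionisation to a 4‑alkynylpyrylium ion, water uptake at the distal alkyne carbon, tautomerisation to the push–pull ylidene ketone); the C7 configuration and C4a=C5 geometry are left open because step 9 erases both.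

Step 7
Reactants: 11 6-[(1E,3E,5S)-3,5-dimethylhepta-1,3-dien-1-yl]-4-(3-hydroxy-2-oxobutylidene)-4H-pyran-3-yl trifluoromethanesulfonate
Product: 12 4-(3-acetoxy-2-oxobutylidene)-6-[(1E,3E,5S)-3,5-dimethylhepta-1,3-dien-1-yl]-4H-pyran-3-yl trifluoromethanesulfonate
Conditions: Ac2O, pyridine, DMAP (cat.), CH2Cl2, 0 °C
Reagents that add atoms: acetic anhydride, CC(=O)OC(C)=O
Why: DMAP‑catalysed acylation of the secondary α‑hydroxy ketone installs the acetate of the target before the quaternary centre is made.

Step 8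
Reactants: 12 4-(3-acetoxy-2-oxobutylidene)-6-[(1E,3E,5S)-3,5-dimethylhepta-1,3-dien-1-yl]-4H-pyran-3-yl trifluoromethanesulfonate
Product: 13 4-(3-acetoxy-1-chloro-2-oxobutylidene)-6-[(1E,3E,5S)-3,5-dimethylhepta-1,3-dien-1-yl]-4H-pyran-3-yl trifluoromethanesulfonate
Conditions: NCS (1 equiv), MeCN, 0 °C
Reagents that add atoms: N-chlorosuccinimide, O=C1CCC(=O)N1Cl
Why: electrophilic chlorination at C5, the α‑carbon of the doubly vinylogous ester, where attack gives a pyrylium ion that loses H+; this should be the most nucleophilic carbon of the push–pull system.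

Step 9
Reactants: 13 4-(3-acetoxy-1-chloro-2-oxobutylidene)-6-[(1E,3E,5S)-3,5-dimethylhepta-1,3-dien-1-yl]-4H-pyran-3-yl trifluoromethanesulfonate
Product: 14 (+)-sclerotiorin [(7R)-5-chloro-3-[(1E,3E,5S)-3,5-dimethylhepta-1,3-dien-1-yl]-7-methyl-6,8-dioxo-7,8-dihydro-6H-isochromen-7-yl acetate]
Conditions: Pd2(dba)3 (cat.), DTBM-SEGPHOS (cat.; the enantiomer that leads to 7R, to be assigned in a first run), CO (5 bar), iPr2NEt, 1,4-dioxane, 60 °C
Reagents that add atoms: carbon monoxide, [C-]#[O+]
Why: Proposed new method: oxidative addition of Pd(0)L* into the C8a–OTf bond and CO insertion should give a cationic acylpalladium that chelates the C6 ketone (seven‑membered ring); this acidifies C7–H, the only enolisable position, so the amine forms a palladium enolate, and C–C reductive elimination joins C8 to C7. The closest known reaction types are the intramolecular C‑trapping of acylpalladium species by ketone enolates to cyclic 1,3‑diketones, the carbonylative α‑arylation of ketones, and Pd/bisphosphine‑catalysed asymmetric α‑arylation that sets quaternary centres; an enantioselective carbonylative version is not known. The carbocycle closes by a 6‑(enolendo)‑exo‑trig C‑acylation in which CO supplies C8 (a 5+1 annulation), while O‑acylation would require an eight‑membered lactone. C7 is the only new stereocentre and should be controlled by the chiral bisphosphine on palladium, which selects the face of the planar enolate; both C7 epimers of 13 give the same enolate and the push–pull C4a=C5 bond rotates, so all stereoisomers of 13 converge on one product. The step needs CO insertion to outrun direct α‑alkenylation (a five‑membered ring) and acetyl migration in the enolate; CO pressure, the weak amine base and the non‑coordinating triflate counter‑ion are chosen for this, and the C5–Cl bond is expected to remain inert towards Pd(0) under these conditions.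

**Compound list**
1 | (S)-2-methylbutan-1-ol | CC[C@H](C)CO | starting material
2 | (S)-2-methylbutanal | CC[C@H](C)C=O | intermediate
3 | 2-(triphenylphosphoranylidene)propanal | CC(C=O)=P(c1ccccc1)(c1ccccc1)c1ccccc1 | starting material
4 | (2E,4S)-2,4-dimethylhex-2-enal | CC[C@H](C)/C=C(C)/C=O | intermediate
5 | chlorokojic acid, 2-(chloromethyl)-5-hydroxy-4H-pyran-4-one | O=C1C=C(CCl)OC=C1O | starting material
6 | 6-(chloromethyl)-4-oxo-4H-pyran-3-yl trifluoromethanesulfonate | O=C1C=C(CCl)OC=C1OS(=O)(=O)C(F)(F)F | intermediate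
7 | diethyl {[4-oxo-5-(trifluoromethanesulfonyloxy)-4H-pyran-2-yl]methyl}phosphonate | CCOP(=O)(OCC)CC1=CC(=O)C(OS(=O)(=O)C(F)(F)F)=CO1 | intermediate
8 | 6-[(1E,3E,5S)-3,5-dimethylhepta-1,3-dien-1-yl]-4-oxo-4H-pyran-3-yl trifluoromethanesulfonate | CC[C@H](C)/C=C(C)/C=C/C1=CC(=O)C(OS(=O)(=O)C(F)(F)F)=CO1 | intermediate
9 | but-3-yn-2-ol (racemic) | CC(O)C#C | starting material
10 | 6-[(1E,3E,5S)-3,5-dimethylhepta-1,3-dien-1-yl]-4-hydroxy-4-(3-hydroxybut-1-yn-1-yl)-4H-pyran-3-yl trifluoromethanesulfonate (diastereomer mixture) | CC[C@H](C)/C=C(C)/C=C/C1=CC(O)(C#CC(C)O)C(OS(=O)(=O)C(F)(F)F)=CO1 | intermediate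
11 | 6-[(1E,3E,5S)-3,5-dimethylhepta-1,3-dien-1-yl]-4-(3-hydroxy-2-oxobutylidene)-4H-pyran-3-yl trifluoromethanesulfonate (E/Z, C7 epimers) | CC[C@H](C)/C=C(C)/C=C/C1=CC(=CC(=O)C(C)O)C(OS(=O)(=O)C(F)(F)F)=CO1 | intermediate
12 | 4-(3-acetoxy-2-oxobutylidene)-6-[(1E,3E,5S)-3,5-dimethylhepta-1,3-dien-1-yl]-4H-pyran-3-yl trifluoromethanesulfonate (E/Z, C7 epimers) | CC[C@H](C)/C=C(C)/C=C/C1=CC(=CC(=O)C(C)OC(C)=O)C(OS(=O)(=O)C(F)(F)F)=CO1 | intermediate
13 | 4-(3-acetoxy-1-chloro-2-oxobutylidene)-6-[(1E,3E,5S)-3,5-dimethylhepta-1,3-dien-1-yl]-4H-pyran-3-yl trifluoromethanesulfonate (E/Z, C7 epimers) | CC[C@H](C)/C=C(C)/C=C/C1=CC(=C(Cl)C(=O)C(C)OC(C)=O)C(OS(=O)(=O)C(F)(F)F)=CO1 | intermediate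
14 | (+)-sclerotiorin, (7R)-5-chloro-3-[(1E,3E,5S)-3,5-dimethylhepta-1,3-dien-1-yl]-7-methyl-6,8-dioxo-7,8-dihydro-6H-isochromen-7-yl acetate | CC[C@H](C)/C=C(C)/C=C/C1=CC2=C(Cl)C(=O)[C@](C)(OC(C)=O)C(=O)C2=CO1 | target

**Step count and risks**
Total steps: 9. Longest linear sequence: 7 steps (5 → 6 → 7 → 8 → 11 → 12 → 13 → 14; the branch from 1 is equally long).

Steps most likely to fail:

1. Step 9 (Proposed new method). The palladium enolate may show poor facial discrimination; the ring may also close without CO (direct α‑alkenylation to a five‑membered ring), or the acetyl group may migrate in the enolate before C‑acylation. The fallback uses known reaction types, sets out from 11 and returns at 14, and still closes the carbocycle last. Compound 11 is chlorinated at C5 with NCS to 4-(1-chloro-3-hydroxy-2-oxobutylidene)-6-[(1E,3E,5S)-3,5-dimethylhepta-1,3-dien-1-yl]-4H-pyran-3-yl trifluoromethanesulfonate F1. Palladium‑catalysed reductive carbonylation of the triflate (CO, Et3SiH) gives the C8a aldehyde 4-(1-chloro-3-hydroxy-2-oxobutylidene)-6-[(1E,3E,5S)-3,5-dimethylhepta-1,3-dien-1-yl]-4H-pyran-3-carbaldehyde F2. Dess–Martin oxidation of the C7 carbinol gives the 1,2‑diketone 4-(1-chloro-2,3-dioxobutylidene)-6-[(1E,3E,5S)-3,5-dimethylhepta-1,3-dien-1-yl]-4H-pyran-3-carbaldehyde F3. An enantioselective intramolecular crossed aldehyde–ketone benzoin reaction, with a chiral aminoindanol‑derived triazolylidene carbene, should join C8 to the more electrophilic C7 ketone and give (7R)-7-deacetylsclerotiorin F4. Acetylation (Ac2O, DMAP) then gives 14.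

2. Step 6. The acetylide may add in conjugate fashion at C1 of the pyranone or attack the sulfonate sulfur, and water may open the alkynylpyrylium ring before hydration at C6. The fallback sets out from 8 and returns at 12. Thionation of the pyranone carbonyl with Lawesson's reagent gives 6-[(1E,3E,5S)-3,5-dimethylhepta-1,3-dien-1-yl]-4-thioxo-4H-pyran-3-yl trifluoromethanesulfonate F5. 2‑Acetoxypropanoyl chloride and trimethylsilyldiazomethane give 3-acetoxy-1-diazobutan-2-one F6. Rh2(OAc)4‑catalysed coupling of F5 with F6 (a Barton–Kellogg‑type olefination through the thiocarbonyl ylide, with triphenylphosphine taking up the sulfur) forms the C4a=C5 bond at the thiocarbonyl carbon only and gives 12 directly.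

3. Step 4. At 110 °C the phosphite may attack the sulfonate or the pyranone ring instead of displacing chloride. The fallback avoids phosphorus chemistry, sets out from 5 and returns at 8. Zinc/acetic acid reduction of the chloromethyl group gives 5-hydroxy-2-methyl-4H-pyran-4-one F7, and triflation gives 6-methyl-4-oxo-4H-pyran-3-yl trifluoromethanesulfonate F8. Vinylogous aldol addition of its lithium dienolate (LiHMDS, −78 °C) to enal 4 gives 6-[(3E,5S)-2-hydroxy-3,5-dimethylhept-3-en-1-yl]-4-oxo-4H-pyran-3-yl trifluoromethanesulfonate F9. Mesylation and DBU elimination into conjugation give 8.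

**Further compounds**
F1 | step 9 | 4-(1-chloro-3-hydroxy-2-oxobutylidene)-6-[(1E,3E,5S)-3,5-dimethylhepta-1,3-dien-1-yl]-4H-pyran-3-yl trifluoromethanesulfonate | CC[C@H](C)/C=C(C)/C=C/C1=CC(=C(Cl)C(=O)C(C)O)C(OS(=O)(=O)C(F)(F)F)=CO1
F2 | step 9 | 4-(1-chloro-3-hydroxy-2-oxobutylidene)-6-[(1E,3E,5S)-3,5-dimethylhepta-1,3-dien-1-yl]-4H-pyran-3-carbaldehyde | CC[C@H](C)/C=C(C)/C=C/C1=CC(=C(Cl)C(=O)C(C)O)C(C=O)=CO1
F3 | step 9 | 4-(1-chloro-2,3-dioxobutylidene)-6-[(1E,3E,5S)-3,5-dimethylhepta-1,3-dien-1-yl]-4H-pyran-3-carbaldehyde | CC[C@H](C)/C=C(C)/C=C/C1=CC(=C(Cl)C(=O)C(C)=O)C(C=O)=CO1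
F4 | step 9 | (7R)-7-deacetylsclerotiorin, (7R)-5-chloro-3-[(1E,3E,5S)-3,5-dimethylhepta-1,3-dien-1-yl]-7-hydroxy-7-methyl-6H-isochromene-6,8(7H)-dione | CC[C@H](C)/C=C(C)/C=C/C1=CC2=C(Cl)C(=O)[C@](C)(O)C(=O)C2=CO1
F5 | step 6 | 6-[(1E,3E,5S)-3,5-dimethylhepta-1,3-dien-1-yl]-4-thioxo-4H-pyran-3-yl trifluoromethanesulfonate | CC[C@H](C)/C=C(C)/C=C/C1=CC(=S)C(OS(=O)(=O)C(F)(F)F)=CO1
F6 | step 6 | 3-acetoxy-1-diazobutan-2-one | CC(OC(C)=O)C(=O)C=[N+]=[N-]
F7 | step 4 | 5-hydroxy-2-methyl-4H-pyran-4-one | CC1=CC(=O)C(O)=CO1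
F8 | step 4 | 6-methyl-4-oxo-4H-pyran-3-yl trifluoromethanesulfonate | CC1=CC(=O)C(OS(=O)(=O)C(F)(F)F)=CO1
F9 | step 4 | 6-[(3E,5S)-2-hydroxy-3,5-dimethylhept-3-en-1-yl]-4-oxo-4H-pyran-3-yl trifluoromethanesulfonate | CC[C@H](C)/C=C(C)/C(O)CC1=CC(=O)C(OS(=O)(=O)C(F)(F)F)=CO1
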